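The constants used here are made up.

In a one-step world G has one exit, to J, but this G has competing exits, so we count turnovers per minute on each.

    2 G → G2 (k1 = 0.028 M⁻¹ min⁻¹)
    Z ⇌ G (k2 = 4.3 × 10⁻⁴ min⁻¹)
    G → L (k3 = 2.2 × 10⁻⁶ min⁻¹)
    G ⇌ J (K4 = 6.1, k4 = 7.6 × 10⁻⁴ min⁻¹)
    J ⇌ Z (K5 = 0.11, k5 = 0.0016 min⁻¹)
    G + E → G.E (k6 = 0.024 M⁻¹ min⁻¹)

common to all: E 0.0250 M
- elm: G 0.050 M; one stirred flow tank at steady state, fed with the mixture as stated, mean residence time 40 h
- larch: G 0.050 M; everything together in a closed stirred flask, run for 40 h; time 40 h
- alder: G 0.050 M; a tube with plug flow, the mixed feed as stated, residence time 40 h; time 40 h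
- maple: G 0.050 M (fed, over 32.0 h); a stirred flask in which G is dosed at a steady rate over 32.0 h without added volume, worked up at 40 h; time 40 h

- percentages count the G that a species holds: one G2 counts as two
- a doubled species enters its step squared and goes two at a time
- the stated concentrations are those of everything mixed, before any reaction; amounts are the same in each set-up
- the feed brings no volume worth counting
- run time (larch): 40 h

- the set-up with the highest amount of J at the outlet or at the end, in percent of the G put in ("none" if the first two lie within 2 percentage points) (elm / larch / alder / maple / none)
- amount of J at the outlet or at the end, in percent of the G put in, elm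
- amount of J at the outlet or at the end, in percent of the G put in, larch
- amount of J at the outlet or at the end, in percent of the G put in, alder
- amount of J at the outlet or at the end, in percent of the G put in, maple

At the charge, dimerisation of G to G2 turns over faster than isomerisation of G to J, so J should gain in a set-up that keeps G low. We hold E at its charge and let no J come back. Call the J share the isomerisation rate constant divided by the sum of three terms: that rate constant, 2 times the dimerisation rate constant times G, and the rate constant of capture of G by E times E. Maple is dosed at 2.60 × 10⁻⁵ M min⁻¹, and during the feed we reckon that feed equals turnovers out at G of 0.0126 M. That gives 36.8% as the J share, the selectivity to J, and we take this as maple's yield. In elm, adding washout to the same balance gives G of 0.00911 M, and the share times the G reacted gives J of 33.2%. In larch and alder G falls from the charge, and averaging the share over a complete fall gives 30.3% for each.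

The forecast names maple, with elm 32.5%, larch 29%, alder 29% and maple 38%, on the ground that “anything that keeps G low” favours J. Its larch figure stands below ours and its maple figure above ours.

The simulation gives maple as best, with elm 32.3%, larch 29.1%, alder 29.1% and maple 36.2%, the order of the forecast.

The neighbour flask is maple with E at 0.0063 M. With E held at its charge, capture now turns over at 1.51 × 10⁻⁴ min⁻¹ against 6.00 × 10⁻⁴ min⁻¹ in maple, so the same balance gives G of 0.0149 M, and our reckoned J share moves from 36.8% to 43.5%. Simulated, the neighbour ends with 40.9% of J against 36.2% in maple, and with G.E at 5.78% against 21.0%.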